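**Plan**

1. Retrosynthesis: the α-methylene-γ-butyrolactone is cut at C6–C7 (lactone carbinol carbon to ring-fusion carbon, also a bond of the ten-membered ring) and at C11–C12 (α-carbon to lactone carbonyl), with CO as the C12 unit whose bond to O6 closes in the same operation. This opens both rings to the acyclic (Z,Z)-allenyl enal 22.
2. Enabling feature: the lactone ring O6–C12(=O)–C11(=C13H2)–C7–C6 is the [2+2+1] retron of an aldehyde C=O (C6), the internal C7=C11 bond of a terminal allene and CO. The other eight ring carbons (C8–C10, C1–C5) are the tether.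
3. Chain 22 is cut at C2–C3 (aldol), C1–H (Evans–Tishchenko), C8–C7 (alkynylation) and C11–C13 (Crabbé); both Z-trisubstituted alkenes come from one vinyl iodide, (Z)-3-iodobut-2-en-1-ol.
4. Forward: the chain is joined first (aldol, anti-reduction with acetate transfer, alkynylation, allene, ester); then the ten-membered ring and the lactone close together, and one desilylation finishes.
5. Stereochemistry: alkene geometry from trans-hydroalumination/iodination; C3 from the Ipc2BCl aldol; C1 (1,3-anti) from the Evans–Tishchenko step, which also places the C3 acetate; C8 from the zinc–ProPhenol alkynylation; the ester stereocentre from (R)-2-methylbutanoic acid; C6 and C7 in the key step under control of C8.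

Key step: step 16

Remark on locants: C6 = lactone carbinol carbon, C7 = ring-fusion carbon, C8 = carbon bearing the 2-methylbutanoate, C9=C10 (C10 bears a methyl), C1 = free carbinol, C2 = CH2, C3 = acetoxy carbon, C4=C5 (C4 bears a methyl), C11/C12/C13 = lactone α-carbon, carbonyl and exocyclic CH2.

Assumption: (R)-2-methylbutanoic acid is taken as commercial, and in steps 6 and 10 the antipode of the chiral reagent named is the one expected to attack the Si face of the aldehyde (its mirror image is used should the sense prove opposite).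

**Step 1**
Reactants: 1 but-2-yn-1-ol
Product: 3 (Z)-3-iodobut-2-en-1-ol, via cyclic vinylalanate 2 (not isolated)
Conditions: NaAlH2(OCH2CH2OMe)2, THF, 0 °C to rt; then I2, −78 °C to 0 °C
Reagents that add atoms: iodine, II
Why: Hydroxyl-directed trans-hydroalumination of the propargylic alcohol puts aluminium on C3 cis to the CH2O group in a five-membered alanate, and iodinolysis with retention should give the Z-iodide that fixes the geometry of both ring alkenes.

**Step 2**
Reactants: 3 (Z)-3-iodobut-2-en-1-ol
Product: 4 (Z)-tert-butyl[(3-iodobut-2-en-1-yl)oxy]dimethylsilane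
Conditions: TBSCl, imidazole, CH2Cl2, 0 °C to rt
Reagents that add atoms: tert-butyldimethylsilyl chloride, CC(C)(C)[Si](C)(C)Cl
Why: Standard silyl ether formation gives the oxygen that later becomes the C6 aldehyde a mask that survives every step up to step 14.

**Step 3**
Reactants: 4 (Z)-tert-butyl[(3-iodobut-2-en-1-yl)oxy]dimethylsilane
Product: 6 (Z)-4-[(tert-butyldimethylsilyl)oxy]-2-methylbut-2-enal (C3–C6 piece), via TBS vinyllithium 5 (not isolated)
Conditions: t-BuLi (2.1 equiv), Et2O, −78 °C; then DMF, −78 to 0 °C; aq NH4Cl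
Reagents that add atoms: N,N-dimethylformamide, CN(C)C=O
Why: Iodine–lithium exchange proceeds with retention of alkene geometry and formylation of the vinyllithium should give the Z-enal, which is used at once to avoid Z to E isomerisation.

**Step 4**
Reactants: 3 (Z)-3-iodobut-2-en-1-ol
Product: 7 (Z)-triethyl[(3-iodobut-2-en-1-yl)oxy]silane
Conditions: TESCl, imidazole, CH2Cl2, 0 °C
Reagents that add atoms: chlorotriethylsilane, CC[Si](Cl)(CC)CC
Why: Silyl ether formation with a primary TES group, chosen because it can later be oxidised directly to the aldehyde in the presence of TBS ethers.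

**Step 5**
Reactants: 7 (Z)-triethyl[(3-iodobut-2-en-1-yl)oxy]silane
Product: 9 (Z)-3-methyl-5-[(triethylsilyl)oxy]pent-3-en-2-one (C2, C1, C10, C9, C8 piece), via TES vinyllithium 8 (not isolated)
Conditions: t-BuLi (2.1 equiv), Et2O, −78 °C; then MeC(O)N(OMe)Me, −78 to 0 °C; aq NH4Cl
Reagents that add atoms: N-methoxy-N-methylacetamide, CC(=O)N(C)OC
Why: Iodine–lithium exchange with retention followed by Weinreb ketone synthesis should give the Z-methyl enone without over-addition.

**Step 6**
Reactants: 9 (Z)-3-methyl-5-[(triethylsilyl)oxy]pent-3-en-2-one, 6 (Z)-4-[(tert-butyldimethylsilyl)oxy]-2-methylbut-2-enal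
Product: 11 aldol adduct (open chain C6–C8: C6 OTBS; C3 (S)-OH; C1 ketone; C8 OTES; 4Z and 9Z), via enol borinate 10 (not isolated)
Conditions: (+)-Ipc2BCl, Et3N, Et2O, −78 to 0 °C; then 6, −78 to −20 °C; H2O2, pH 7 buffer, MeOH, 0 °C
Reagents that add atoms: none
Why: Paterson boron aldol: Ipc2BCl/Et3N enolises the methyl ketone regioselectively and the chiral enol borinate is expected to add to the Si face of enal 6 through a boat-like transition state, which sets C3 as S; any antipodal material becomes a separable diastereomer once C8 is installed.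

**Step 7**
Reactants: 11 aldol adduct
Product: 12 anti-1,3-diol monoacetate (C3 (S)-OAc; C1 (S)-OH)
Conditions: SmI2 (0.3 equiv), CH3CHO (6 equiv), THF, −10 °C
Reagents that add atoms: acetaldehyde, CC=O
Why: Evans–Tishchenko reduction: the C3 hydroxyl forms a hemiacetal with acetaldehyde and delivers hydride intramolecularly through a samarium-bound six-membered transition state, which should set C1 as S (1,3-anti) and leaves the acetate on O3 as in the target.

**Step 8**
Reactants: 12 anti-1,3-diol monoacetate
Product: 13 C1 TBS ether of 12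
Conditions: TBSOTf, 2,6-lutidine, CH2Cl2, −78 °C
Reagents that add atoms: tert-butyldimethylsilyl trifluoromethanesulfonate, CC(C)(C)[Si](C)(C)OS(=O)(=O)C(F)(F)F
Why: Silylation with the silyl triflate masks the C1 hydroxyl, which would otherwise form a lactol with the C8 aldehyde or add in oxa-Michael fashion to the later C6 enal.

**Step 9**
Reactants: 13 C1 TBS ether
Product: 14 C8 (Z)-enal (C6 OTBS; C3 OAc; C1 OTBS)
Conditions: (COCl)2, DMSO, CH2Cl2, −78 to −40 °C; then Et3N, −78 to 0 °C
Reagents that add atoms: none
Why: Direct Swern oxidation of a primary TES ether: the chlorodimethylsulfonium ion attacks the least hindered silyl ether oxygen, so the TES ether is cleaved and oxidised in one operation to the Z-enal while the TBS ethers and the acetate persist.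

**Step 10**
Reactants: 14 C8 (Z)-enal
Product: 15 C8 (R)-propargylic alcohol with TMS-capped alkyne (C7≡C11)
Conditions: Me2Zn (3 equiv), (S,S)-ProPhenol (20 mol%), Ph3PO (40 mol%), HC≡CSiMe3 (3 equiv), toluene, 4 °C
Reagents that add atoms: ethynyltrimethylsilane, C#C[Si](C)(C)C
Why: Trost zinc–ProPhenol alkynylation: the dinuclear zinc catalyst delivers the alkynyl group to the Si face of the enal, which should set C8 as R under reagent control without touching the acetate.

**Step 11**
Reactants: 15 TMS-capped propargylic alcohol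
Product: 16 terminal alkynol
Conditions: AgNO3 (0.1 equiv), acetone/H2O/CH2Cl2, rt
Reagents that add atoms: none
Why: Silver-catalysed protodesilylation removes the alkynyl TMS group under neutral conditions, chosen over K2CO3/MeOH so that the C3 acetate and the silyl ethers survive.

**Step 12**
Reactants: 16 terminal alkynol
Product: 18 C8 α-allenol (C7=C11=C13H2), via Mannich base 17 (not isolated)
Conditions: CuI (0.5 equiv), Cy2NH, (CH2O)n, 1,4-dioxane, reflux
Reagents that add atoms: paraformaldehyde (formaldehyde unit), C=O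
Why: Crabbé–Ma homologation: the Mannich base undergoes copper-mediated 1,5-hydride transfer and loss of imine to give the terminal allene, adding C13 without touching the C8 stereocentre.

**Step 13**
Reactants: 18 C8 α-allenol, 19 (R)-2-methylbutanoic acid
Product: 20 allenyl (R)-2-methylbutanoate (C6 OTBS; C1 OTBS)
Conditions: DCC, DMAP (0.1 equiv), CH2Cl2, 0 °C to rt
Reagents that add atoms: none
Why: Steglich esterification of the secondary allenol installs the ester stereocentre from the chiral pool; low temperature and catalytic DMAP should avoid epimerisation of the acid α-centre.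

**Step 14**
Reactants: 20 allenyl ester
Product: 21 C6 primary allylic alcohol
Conditions: HF·pyridine, pyridine, THF, 0 °C
Reagents that add atoms: none
Why: Selective desilylation: the primary allylic TBS ether is cleaved much faster than the hindered secondary one by buffered HF·pyridine, and the acidic medium avoids acetate migration.

**Step 15**
Reactants: 21 C6 primary allylic alcohol
Product: 22 (Z,Z)-allenyl enal (C6 aldehyde; C3 OAc; C1 OTBS; C8 ester; terminal allene)
Conditions: MnO2, CH2Cl2, rt
Reagents that add atoms: none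
Why: Allylic oxidation with MnO2 under neutral heterogeneous conditions should preserve the Z-enal, the allene and both esters.

**Step 16**
Reactants: 22 (Z,Z)-allenyl enal
Product: 23 O1-TBS ether of the target (ten-membered ring cis-fused to the α-methylene lactone)
Conditions: Ru3(CO)12 (5 mol%), CO (20 atm), 1,4-dioxane, 120 °C, substrate added by syringe pump to 0.002 M
Reagents that add atoms: carbon monoxide, [C-]#[O+]
Why: Proposed new method: a ruthenium carbonyl fragment binds the aldehyde C=O and the internal C7=C11 bond of the allene and couples them oxidatively to an oxaruthenacyclopentane (C6–C7 bond), CO inserts into the Ru–C11 bond (C11–C12 bond) and C–O reductive elimination releases the α-methylene lactone; the closest known reaction type is the Ru3(CO)12-catalysed carbonylative [2+2+1] (hetero-Pauson–Khand) cyclisation of allenyl aldehydes to bicyclic α-methylene-γ-butyrolactones, so far shown only where a five- or six-membered ring is closed. The ten-membered carbocycle closes in the oxidative coupling in a 10-exo mode on both π-bonds (the aldehyde oxygen and C11=C13 stay outside the ring), and the five-membered lactone closes by carbonyl insertion and reductive elimination on the same metal centre. C6 and C7 arise together: both bonds at ruthenium are made on one face of the metallacycle, so the tether ends C5 and C8 are cis and the ring fusion is cis, and the C8 stereocentre selects the allene face by placing its acyloxy group anti to the incoming metal-bound aldehyde with H8 outside. The step needs ring closure to beat oligomerisation and the internal allene bond to react in preference to the terminal one; pseudo-high dilution, the two Z-trisubstituted alkenes that fold the chain ends towards each other and the known preference of this catalysis for the substituted allene bond should secure this. The O8 ester and the O1 silyl ether block ruthenium-catalysed cyclocarbonylation of a free allenol and oxa-Michael addition to the enal.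

**Step 17**
Reactants: 23 O1-TBS ether of the target
Product: 24 target CNP0282531.1
Conditions: HF·pyridine, THF, 0 °C to rt
Reagents that add atoms: none
Why: Acidic fluoride desilylation frees the C1 hydroxyl without base, so that neither O3 to O1 acetyl migration nor conjugate addition to the α-methylene lactone should occur.

**Compound list**

1 | but-2-yn-1-ol | CC#CCO | starting material
2 | sodium cyclic vinylalanate from 1 (five-membered O–Al–C3=C2–C1 ring, two 2-methoxyethoxy groups on Al; not isolated) | [Na+].CC1=CCO[Al-]1(OCCOC)OCCOC | intermediate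
3 | (Z)-3-iodobut-2-en-1-ol | OC/C=C(/C)I | intermediate
4 | (Z)-tert-butyl[(3-iodobut-2-en-1-yl)oxy]dimethylsilane | CC(C)(C)[Si](C)(C)OC/C=C(/C)I | intermediate
5 | (Z)-vinyllithium from 4 (not isolated) | CC(C)(C)[Si](C)(C)OC/C=C(/C)[Li] | intermediate
6 | (Z)-4-[(tert-butyldimethylsilyl)oxy]-2-methylbut-2-enal | CC(C)(C)[Si](C)(C)OC/C=C(/C)C=O | intermediate
7 | (Z)-triethyl[(3-iodobut-2-en-1-yl)oxy]silane | CC[Si](CC)(CC)OC/C=C(/C)I | intermediate
8 | (Z)-vinyllithium from 7 (not isolated) | CC[Si](CC)(CC)OC/C=C(/C)[Li] | intermediate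
9 | (Z)-3-methyl-5-[(triethylsilyl)oxy]pent-3-en-2-one | CC(=O)/C(C)=C\CO[Si](CC)(CC)CC | intermediate
10 | diisopinocampheyl enol borinate of 9 (Ipc groups from (−)-α-pinene; not isolated) | C=C(OB([C@H]1C[C@H]2C[C@@H]([C@@H]1C)C2(C)C)[C@H]1C[C@H]2C[C@@H]([C@@H]1C)C2(C)C)/C(C)=C\CO[Si](CC)(CC)CC | intermediate
11 | (2Z,6S,7Z)-9-[(tert-butyldimethylsilyl)oxy]-6-hydroxy-3,7-dimethyl-1-[(triethylsilyl)oxy]nona-2,7-dien-4-one (aldol adduct, C3 S) | CC(C)(C)[Si](C)(C)OC/C=C(/C)[C@@H](O)CC(=O)/C(C)=C\CO[Si](CC)(CC)CC | intermediate
12 | (2Z,4S,6S,7Z)-9-[(tert-butyldimethylsilyl)oxy]-4-hydroxy-3,7-dimethyl-1-[(triethylsilyl)oxy]nona-2,7-dien-6-yl acetate (C3 S acetate, C1 S alcohol) | CC(C)(C)[Si](C)(C)OC/C=C(/C)[C@@H](OC(C)=O)C[C@H](O)/C(C)=C\CO[Si](CC)(CC)CC | intermediate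
13 | C1 TBS ether of 12 (1S,3S; 4Z,9Z) | CC(C)(C)[Si](C)(C)OC/C=C(/C)[C@@H](OC(C)=O)C[C@H](O[Si](C)(C)C(C)(C)C)/C(C)=C\CO[Si](CC)(CC)CC | intermediate
14 | (2Z,4S,6S,7Z)-4,9-bis[(tert-butyldimethylsilyl)oxy]-3,7-dimethyl-1-oxonona-2,7-dien-6-yl acetate (C8 enal) | CC(C)(C)[Si](C)(C)OC/C=C(/C)[C@@H](OC(C)=O)C[C@H](O[Si](C)(C)C(C)(C)C)/C(C)=C\C=O | intermediate
15 | C8 (R)-propargylic alcohol, TMS-capped alkyne (1S,3S,8R; 4Z,9Z) | CC(C)(C)[Si](C)(C)OC/C=C(/C)[C@@H](OC(C)=O)C[C@H](O[Si](C)(C)C(C)(C)C)/C(C)=C\[C@@H](O)C#C[Si](C)(C)C | intermediate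
16 | C8 (R)-propargylic alcohol, terminal alkyne | CC(C)(C)[Si](C)(C)OC/C=C(/C)[C@@H](OC(C)=O)C[C@H](O[Si](C)(C)C(C)(C)C)/C(C)=C\[C@@H](O)C#C | intermediate
17 | Mannich base of 16 (N,N-dicyclohexylaminomethyl on the alkyne terminus; not isolated) | CC(C)(C)[Si](C)(C)OC/C=C(/C)[C@@H](OC(C)=O)C[C@H](O[Si](C)(C)C(C)(C)C)/C(C)=C\[C@@H](O)C#CCN(C1CCCCC1)C1CCCCC1 | intermediate
18 | C8 α-allenol (terminal allene C7=C11=C13H2; C8 S by CIP, same spatial arrangement as in 15) | CC(C)(C)[Si](C)(C)OC/C=C(/C)[C@@H](OC(C)=O)C[C@H](O[Si](C)(C)C(C)(C)C)/C(C)=C\[C@@H](O)C=C=C | intermediate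
19 | (R)-2-methylbutanoic acid | CC[C@@H](C)C(=O)O | starting material
20 | C8 allenyl (2R)-2-methylbutanoate (C6 OTBS, C3 OAc, C1 OTBS) | CC(C)(C)[Si](C)(C)OC/C=C(/C)[C@@H](OC(C)=O)C[C@H](O[Si](C)(C)C(C)(C)C)/C(C)=C\[C@@H](OC(=O)[C@H](C)CC)C=C=C | intermediate
21 | C6 primary allylic alcohol from 20 | OC/C=C(/C)[C@@H](OC(C)=O)C[C@H](O[Si](C)(C)C(C)(C)C)/C(C)=C\[C@@H](OC(=O)[C@H](C)CC)C=C=C | intermediate
22 | (Z,Z)-allenyl enal (C6 aldehyde, C3 OAc, C1 OTBS, C8 ester, terminal allene) | O=C/C=C(/C)[C@@H](OC(C)=O)C[C@H](O[Si](C)(C)C(C)(C)C)/C(C)=C\[C@@H](OC(=O)[C@H](C)CC)C=C=C | intermediate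
23 | O1-TBS ether of the target (1S,3S,6S,7R,8R; 4Z,9Z; cis-fused α-methylene lactone) | C=C1C(=O)O[C@H]2/C=C(/C)[C@@H](OC(C)=O)C[C@H](O[Si](C)(C)C(C)(C)C)/C(C)=C\[C@@H](OC(=O)[C@H](C)CC)[C@@H]12 | intermediate
24 | CNP0282531.1: (1S,3S,6S,7R,8R)-3-acetoxy-1-hydroxy-8-[(2R)-2-methylbutanoyloxy]germacra-4Z,9Z,11(13)-trien-12,6-olide (locants as defined above) | C=C1C(=O)O[C@H]2/C=C(/C)[C@@H](OC(C)=O)C[C@H](O)/C(C)=C\[C@@H](OC(=O)[C@H](C)CC)[C@@H]12 | target

**Step count and risks**

Total steps: 17. Longest linear sequence: 15 (steps 1–3 and 6–17).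

Steps most likely to fail:

1. Step 16. The chain ends may fail to meet on ruthenium, so that intermolecular coupling, decarbonylation or Z to E isomerisation of the enal outruns ring closure; facial selection at the allene may be poor, or the allenylic ester may ionise. Fallback, from 22 back to 23, separating the two bond formations: Pd(PPh3)4-catalysed distannylation of the allene with (Bu3Sn)2 (THF, rt) should give the 2,3-bis(tributylstannyl)alkene F1 (allylstannane at C13, vinylstannane at C11). BF3·OEt2 at −78 °C under high dilution would close the ten-membered ring by intramolecular allylstannane–aldehyde addition through C7 to the hydroxy vinylstannane F2. Iododestannylation (I2, CH2Cl2, 0 °C) would give the vinyl iodide F3, and carbonylative lactonisation (Pd(PPh3)4, CO 1 atm, Et3N, MeCN, 60 °C) would form C11–C12 and return to 23. The C6/C7 relationship would then be set in the allylation and would have to be checked.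

2. Step 6. Enantioface discrimination in a methyl ketone boron aldol may be low, and the α-methyl Z-enal may isomerise under the Lewis-acidic conditions. Fallback, from 6 back to 11, with auxiliary control: a titanium enolate acetate aldol of (R)-3-acetyl-4-benzylthiazolidine-2-thione (TiCl4, i-Pr2NEt, CH2Cl2, −78 °C; the auxiliary antipode that gives the 3S carbinol as major, separable diastereomer is used) should give the thioimide aldol F4. Transamidation with MeNHOMe·HCl and imidazole would give the β-hydroxy Weinreb amide F5, and addition of vinyllithium 8 (2.5 equiv, −78 °C) would return to 11.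

3. Step 12. Hydride transfer from the Mannich base may stall, and copper may cycloisomerise the α-allenol at reflux. Fallback, from 14 back to 20, making the allene by a reductive 1,3-transposition at low temperature: zinc–ProPhenol addition of 4-methoxybenzyl propargyl ether to 14 should give the propargylic alcohol F6. Steglich esterification with 19 would give the ester F7 and DDQ (CH2Cl2, pH 7 buffer) the primary propargylic alcohol F8. Myers allene synthesis (2-nitrobenzenesulfonylhydrazide, PPh3, DEAD, THF, −15 °C to rt) would then deliver 20 directly.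

**Further compounds**

F1 | step 16 | 2,3-bis(tributylstannyl)alkene from 22 (allylstannane at C13, vinylstannane at C11; C7=C11 geometry not defined) | O=C/C=C(/C)[C@@H](OC(C)=O)C[C@H](O[Si](C)(C)C(C)(C)C)/C(C)=C\[C@@H](OC(=O)[C@H](C)CC)C=C(C[Sn](CCCC)(CCCC)CCCC)[Sn](CCCC)(CCCC)CCCC
F2 | step 16 | ten-membered C6 alcohol bearing a 1-(tributylstannyl)vinyl group on C7 | O[C@H]1/C=C(/C)[C@@H](OC(C)=O)C[C@H](O[Si](C)(C)C(C)(C)C)/C(C)=C\[C@@H](OC(=O)[C@H](C)CC)[C@H]1C(=C)[Sn](CCCC)(CCCC)CCCC
F3 | step 16 | ten-membered C6 alcohol bearing a 1-iodovinyl group on C7 | O[C@H]1/C=C(/C)[C@@H](OC(C)=O)C[C@H](O[Si](C)(C)C(C)(C)C)/C(C)=C\[C@@H](OC(=O)[C@H](C)CC)[C@H]1C(=C)I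
F4 | step 6 | thioimide aldol of 6 with (R)-3-acetyl-4-benzylthiazolidine-2-thione (C3 S) | CC(C)(C)[Si](C)(C)OC/C=C(/C)[C@@H](O)CC(=O)N1C(=S)SC[C@H]1Cc1ccccc1
F5 | step 6 | β-hydroxy Weinreb amide (C3 S) | CC(C)(C)[Si](C)(C)OC/C=C(/C)[C@@H](O)CC(=O)N(C)OC
F6 | step 12 | C8 (R)-propargylic alcohol with 4-methoxybenzyloxymethyl on the alkyne | CC(C)(C)[Si](C)(C)OC/C=C(/C)[C@@H](OC(C)=O)C[C@H](O[Si](C)(C)C(C)(C)C)/C(C)=C\[C@@H](O)C#CCOCc1ccc(OC)cc1
F7 | step 12 | C8 (2R)-2-methylbutanoate of F6 | CC(C)(C)[Si](C)(C)OC/C=C(/C)[C@@H](OC(C)=O)C[C@H](O[Si](C)(C)C(C)(C)C)/C(C)=C\[C@@H](OC(=O)[C@H](C)CC)C#CCOCc1ccc(OC)cc1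
F8 | step 12 | primary propargylic alcohol from F7 | CC(C)(C)[Si](C)(C)OC/C=C(/C)[C@@H](OC(C)=O)C[C@H](O[Si](C)(C)C(C)(C)C)/C(C)=C\[C@@H](OC(=O)[C@H](C)CC)C#CCO
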